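Late in a run, the turning of reagent into homo dimer still has no way back, while the other steps are written with one, so one reagent molecule is worth following.

| flask | starting material | reagent | catalyst | time |
|---|---|---|---|---|
| red | 0.050 M | 0.600 equiv | 10 mol% | 2.0 min |
| blue | 0.050 M | 0.900 equiv | 10 mol% | 2.0 min |
    starting material + reagent ⇌ isomer of the product A (K1 = 83 M⁻¹, k1 = 0.23 M⁻¹ s⁻¹)
    starting material + reagent ⇌ target (K2 = 13 M⁻¹, k2 = 15 M⁻¹ s⁻¹)
    target + catalyst ⇌ isomer of the product A + catalyst, rate k3*[catalyst]*[target] forward; the back reaction follows from the equilibrium constant (k3 = 0.13 M⁻¹ s⁻¹)
    2 reagent → homo dimer (k4 = 0.38 M⁻¹ s⁻¹)
    target ⇌ isomer of the product B (K5 = 0.89, k5 = 0.0020 s⁻¹)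
- which of these there is most of at the end, counted by the starting material in it, red (starting material / isomer of the product B / isomer of the product A / target)
- which of these there is most of at the end, counted by the starting material in it, blue (starting material / isomer of the product B / isomer of the product A / target)
- amount of the one of these that there is most of at the end, in percent of the starting material charged, red
- amount of the one of these that there is most of at the end, in percent of the starting material charged, blue
- for a step with 2 of a species take k times the square, and two of it per event
- run time (red): 2.0 min

1. Bench rule: reagent, charged at 0.600 equiv in red and 0.900 equiv in blue, is the limiting reagent. If each molecule took one starting material, the free fraction left would be 40.0 % in red and 10.0 % in blue.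

2. Follow one reagent molecule. In red, starting material goes into target with a forward half-life of 1.5 s, shorter than the 1.7 min into isomer of the product A. But nearly all of the molecules in target leave by the way back, so target is a waiting room, a pre-equilibrium.

3. The fork lies at free reagent. Let a and b be the free fractions of starting material and reagent, both on the starting material charge. Capture goes as 0.23 times a, and loss to homo dimer as 2 times 0.38 times b.

4. At the charge, loss over capture is 1.98 in red and 2.97 in blue. Loss runs faster than capture, so the bench rule stops here.

5. Taking a as one and b as the charge gives 0.335 in red and 0.252 in blue. This is the part of the reagent used at that moment by step 1 and homo dimer together that goes by step 1, forward rates alone: the capture share. It belongs to the charge, and a and b move during the run.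

6. A rough estimate holds the share at its value for the charge and takes charge times share as bound. My estimate therefore puts free starting material on top, at 79.9 % in red and 77.4 % in blue. It is no limit, since steps 1 and 2 run back.

7. The forecast names starting material for red and starting material for blue, at 74 % and 68 %, with reagent “largely lost to homo dimer”. Its figures stand lower than mine.

The simulation gives starting material on top in both flasks at 2.0 min, 73.8 % in red and 67.9 % in blue, and red still has 19 % of its reagent free. With the free fractions of that time, the capture share of red has climbed from 0.335 at the charge to 0.658. In blue it has climbed from 0.252 to 0.585.

The numbers were chosen freely; no experiment stands behind them.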